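**Retrosynthetic overview**
1. The vanillate ester C–O bond and the C9 carbinol come last, together: vanillic acid 20 adds syn-1,4 across the monoepoxide 21 of diene 16.
2. Diene 16 comes from hydroazulenone 14 by removing the ketone oxygen (dienyl triflate, formate hydrogenolysis).
3. Key step: 14 arises by a 1,2-shift of the ring-fusion C–C bond in cis-decalin triol monomesylate 13 (six–six to five–seven), which sets C5 and carries C1 over unchanged.
4. Triol 12 comes from dienone 9 (isopropyl addition, hydroxyl-directed dihydroxylation); 9 comes from an auxiliary-controlled Robinson annulation of 2,5-dimethylcyclohexanone with methyl vinyl ketone, then dehydrogenation.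
5. Ring order: ring B (six-membered, bought), ring A (six-membered, annulated), then A contracts to the cyclopentane while B expands to the cycloheptene. Vanillic acid is made from catechol.

Assumption: the 1-phenylethylamine auxiliary induces in the same sense with 2,5-dimethylcyclohexanone as with 2-methylcyclohexanone (about 90% ee expected, raised by one recrystallisation of triol 12).

Locants C1–C10 in the comments are those of the target core: C1 (quaternary, methyl), C2, C3, C4 (isopropyl carbinol), C5 (ring-fusion CH), C6 (ester carbon), C7=C8 (C8 methyl), C9 (carbinol), C10. The β face carries the angular methyl; the α face carries H-5.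

**Route**

Step 1
Reactants: 1 3-methylcyclohex-2-en-1-one
Product: 2 3,6-dimethylcyclohex-2-en-1-one (racemic)
Conditions: lithium diisopropylamide, THF, −78 °C; MeI, −78 → 0 °C
Reagents that add atoms: iodomethane, CI
Why: Kinetic α′-deprotonation gives the cross-conjugated lithium dienolate, which is methylated by SN2 alkylation; the new stereocentre is racemic and is re-formed in step 4.

Step 2
Reactants: 2 3,6-dimethylcyclohex-2-en-1-one
Product: 3 2,5-dimethylcyclohexan-1-one (cis/trans mixture)
Conditions: H2 (1 atm), 10% Pd/C, EtOAc, 20 °C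
Reagents that add atoms: none
Why: Heterogeneous catalytic hydrogenation saturates the conjugated C=C bond only; the isomer mixture is harmless because one centre is re-formed in step 4 and the other becomes sp2 in step 5.

Step 3
Reactants: 3 2,5-dimethylcyclohexan-1-one
Product: 4 N-[(1R)-1-phenylethyl]-2,5-dimethylcyclohexan-1-imine (isomer mixture)
Conditions: (R)-1-phenylethylamine, TsOH (cat.), toluene, reflux, Dean–Stark
Reagents that add atoms: (R)-1-phenylethylamine, C[C@@H](N)c1ccccc1
Why: Acid-catalysed imine condensation with azeotropic removal of water installs the chiral auxiliary.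

Step 4
Reactants: 4 N-[(1R)-1-phenylethyl]-2,5-dimethylcyclohexan-1-imine; 5 but-3-en-2-one
Product: 8 (4aS)-4a,7-dimethyl-4,4a,5,6,7,8-hexahydronaphthalen-2(3H)-one (C7 epimers), via Michael-adduct imine 6 (not isolated), via diketone 7 (not isolated)
Conditions: 5, THF, 40 °C; then 10% aq. AcOH, 20 °C; then KOH, MeOH, 65 °C
Reagents that add atoms: none
Why: Deracemising aza-ene-type Michael addition of the more substituted secondary enamine tautomer, anti to the auxiliary phenyl group, sets the quaternary centre (S); hydrolysis and aldol condensation (Robinson annulation) then close ring A.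

Step 5
Reactants: 8 (4aS)-4a,7-dimethyl-4,4a,5,6,7,8-hexahydronaphthalen-2(3H)-one
Product: 9 (4aS)-4a,7-dimethyl-4,4a,5,6-tetrahydronaphthalen-2(3H)-one
Conditions: chloranil, t-BuOH, reflux
Reagents that add atoms: none
Why: Quinone dehydrogenation through the heteroannular dienol (hydride abstraction at the tertiary allylic position) gives the linear dienone and merges the two epimers at the secondary methyl carbon.

Step 6
Reactants: 9 (4aS)-4a,7-dimethyl-4,4a,5,6-tetrahydronaphthalen-2(3H)-one; 10 isopropylmagnesium chloride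
Product: 11 (2R,4aS)-4a,7-dimethyl-2-(propan-2-yl)-2,3,4,4a,5,6-hexahydronaphthalen-2-ol
Conditions: 10, CeCl3, THF, −78 °C
Reagents that add atoms: none
Why: Organocerium 1,2-addition (no enolisation, no conjugate addition) from the face anti to the angular methyl places the new hydroxyl cis to that methyl (future C4).

Step 7
Reactants: 11 (2R,4aS)-4a,7-dimethyl-2-(propan-2-yl)-2,3,4,4a,5,6-hexahydronaphthalen-2-ol
Product: 12 (1S,2R,4aS,8aR)-4a,7-dimethyl-2-(propan-2-yl)-1,2,3,4,4a,5,6,8a-octahydronaphthalene-1,2,8a-triol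
Conditions: OsO4 (1.05 equiv), TMEDA, CH2Cl2, −78 °C; then aq. Na2SO3, THF, 60 °C
Reagents that add atoms: osmium tetroxide, O=[Os](=O)(=O)=O
Why: Hydrogen-bond-directed syn-dihydroxylation by the OsO4·TMEDA complex delivers both oxygens to the proximal alkene on the face of the tertiary allylic hydroxyl, giving the all-cis triol.

Step 8
Reactants: 12 (1S,2R,4aS,8aR)-4a,7-dimethyl-2-(propan-2-yl)-1,2,3,4,4a,5,6,8a-octahydronaphthalene-1,2,8a-triol
Product: 14 (3R,3aR,8aS)-3-hydroxy-6,8a-dimethyl-3-(propan-2-yl)-2,3,3a,7,8,8a-hexahydroazulen-4(1H)-one, via monomesylate 13 (not isolated)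
Conditions: MsCl, Et3N, THF, −30 °C; then KOtBu, −40 → −10 °C
Reagents that add atoms: none
Why: Sulfene mesylation of the only secondary hydroxyl is followed by an alkoxide-driven semipinacol rearrangement: the equatorial C–OMs bond of the cis-decalin is antiperiplanar to the ring-fusion C–C bond, so the quaternary carbon migrates with retention while C5 is inverted, contracting ring A to the cyclopentane and expanding ring B to the trans-fused cycloheptenone (the tertiary migrating carbon and the conjugated enone product favour this shift over the competing one from the other carbinol).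

Step 9
Reactants: 14 (3R,3aR,8aS)-3-hydroxy-6,8a-dimethyl-3-(propan-2-yl)-2,3,3a,7,8,8a-hexahydroazulen-4(1H)-one
Product: 16 (3R,3aR,8aR)-6,8a-dimethyl-3-(propan-2-yl)-1,2,3,3a,8,8a-hexahydroazulen-3-ol, via dienyl triflate 15 (not isolated)
Conditions: KN(SiMe3)2 (1.95 equiv), THF, −78 → −10 °C; PhNTf2, −78 → 20 °C; then Pd(OAc)2 (5 mol %), PPh3, HCO2H, n-Bu3N, DMF, 60 °C
Reagents that add atoms: none
Why: O-triflation of the equilibrated, endocyclic extended potassium dienolate and palladium-catalysed formate hydrogenolysis of the dienyl triflate remove the ketone oxygen and give the 1,3-diene without touching a stereocentre.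

Step 10
Reactants: 17 benzene-1,2-diol (catechol)
Product: 18 2-methoxyphenol
Conditions: MeI (1.0 equiv), K2CO3, acetone, reflux
Reagents that add atoms: iodomethane, CI
Why: Williamson mono-O-methylation (SN2) of the catechol mono-anion.

Step 11
Reactants: 18 2-methoxyphenol
Product: 19 4-bromo-2-methoxyphenol
Conditions: N-bromosuccinimide, MeCN, 0 °C
Reagents that add atoms: N-bromosuccinimide, O=C1CCC(=O)N1Br
Why: Electrophilic aromatic bromination para to the free hydroxyl, the stronger director.

Step 12
Reactants: 19 4-bromo-2-methoxyphenol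
Product: 20 4-hydroxy-3-methoxybenzoic acid (vanillic acid)
Conditions: CO (1 atm), H2O, Pd(OAc)2 (2 mol %), Xantphos, Et3N, DMF, 90 °C; then aq. HCl
Reagents that add atoms: carbon monoxide, [C-]#[O+]; water, O
Why: Palladium-catalysed hydroxycarbonylation (oxidative addition, CO insertion, hydrolysis of the acyl–palladium species) tolerates the free phenol.

Step 13
Reactants: 16 (3R,3aR,8aR)-6,8a-dimethyl-3-(propan-2-yl)-1,2,3,3a,8,8a-hexahydroazulen-3-ol; 20 4-hydroxy-3-methoxybenzoic acid
Product: 22 (3R,3aS,4S,7S,8aR)-3,7-dihydroxy-6,8a-dimethyl-3-(propan-2-yl)-1,2,3,3a,4,7,8,8a-octahydroazulen-4-yl 4-hydroxy-3-methoxybenzoate, via vinyl epoxide 21 (not isolated)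
Conditions: dimethyldioxirane (1.05 equiv), acetone, −40 °C; evaporate at −20 °C; then add to 20 (1.3 equiv), Pd2(dba)3·CHCl3 (2.5 mol %), PPh3 (12 mol %), THF, 0 → 20 °C
Reagents that add atoms: dimethyldioxirane, CC1(C)OO1
Why: Proposed new method: a one-flask net syn-1,4-hydroxy-aroyloxylation of the diene with an unprotected phenolic acid, not yet shown for an epoxide with a tertiary allylic terminus and a far terminus next to a ring-fusion methine; dimethyldioxirane epoxidises the more electron-rich trisubstituted C8=C9 bond on the α face (anti to the angular methyl), zerovalent palladium ionises the tertiary allylic C8–O bond anti to the oxygen, the C9 alkoxide deprotonates the carboxylic acid (far more acidic than its phenol), and the carboxylate attacks the unsubstituted allyl terminus C6 anti to palladium, so C6–O and C9–O end cis (both α) with the ester on C6 by mechanism; closest known reaction type: palladium-catalysed cis-1,4-addition of carboxylic acids to cyclic 1,3-diene monoepoxides (allylic substitution with double inversion).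

**Compound list**
1 | 3-methylcyclohex-2-en-1-one | CC1=CC(=O)CCC1 | starting material
2 | 3,6-dimethylcyclohex-2-en-1-one (racemic) | CC1=CC(=O)C(C)CC1 | intermediate
3 | 2,5-dimethylcyclohexan-1-one (cis/trans mixture) | CC1CCC(C)CC1=O | intermediate
4 | N-[(1R)-1-phenylethyl]-2,5-dimethylcyclohexan-1-imine (isomer mixture) | CC1CCC(C)CC1=N[C@H](C)c1ccccc1 | intermediate
5 | but-3-en-2-one (methyl vinyl ketone) | CC(=O)C=C | starting material
6 | 4-[(1S)-1,4-dimethyl-2-{[(1R)-1-phenylethyl]imino}cyclohexyl]butan-2-one (ring-methyl epimers) | CC(=O)CC[C@]1(C)CCC(C)CC1=N[C@H](C)c1ccccc1 | intermediate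
7 | (2S)-2,5-dimethyl-2-(3-oxobutyl)cyclohexan-1-one (C5 epimers) | CC(=O)CC[C@]1(C)CCC(C)CC1=O | intermediate
8 | (4aS)-4a,7-dimethyl-4,4a,5,6,7,8-hexahydronaphthalen-2(3H)-one (C7 epimers) | O=C1C=C2CC(C)CC[C@@]2(C)CC1 | intermediate
9 | (4aS)-4a,7-dimethyl-4,4a,5,6-tetrahydronaphthalen-2(3H)-one | O=C1C=C2C=C(C)CC[C@@]2(C)CC1 | intermediate
10 | isopropylmagnesium chloride | CC(C)[Mg]Cl | starting material
11 | (2R,4aS)-4a,7-dimethyl-2-(propan-2-yl)-2,3,4,4a,5,6-hexahydronaphthalen-2-ol (hydroxyl cis to the 4a-methyl) | CC1=CC2=C[C@](O)(C(C)C)CC[C@]2(C)CC1 | intermediate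
12 | (1S,2R,4aS,8aR)-4a,7-dimethyl-2-(propan-2-yl)-1,2,3,4,4a,5,6,8a-octahydronaphthalene-1,2,8a-triol (all three hydroxyls cis to the 4a-methyl) | CC1=C[C@]2(O)[C@@H](O)[C@](O)(C(C)C)CC[C@]2(C)CC1 | intermediate
13 | (1S,2R,4aS,8aR)-2,8a-dihydroxy-4a,7-dimethyl-2-(propan-2-yl)-1,2,3,4,4a,5,6,8a-octahydronaphthalen-1-yl methanesulfonate | CC1=C[C@]2(O)[C@@H](OS(C)(=O)=O)[C@](O)(C(C)C)CC[C@]2(C)CC1 | intermediate
14 | (3R,3aR,8aS)-3-hydroxy-6,8a-dimethyl-3-(propan-2-yl)-2,3,3a,7,8,8a-hexahydroazulen-4(1H)-one (trans-fused) | O=C1C=C(C)CC[C@@]2(C)CC[C@@](O)(C(C)C)[C@H]12 | intermediate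
15 | (3R,3aR,8aR)-3-hydroxy-6,8a-dimethyl-3-(propan-2-yl)-1,2,3,3a,8,8a-hexahydroazulen-4-yl trifluoromethanesulfonate | O=S(=O)(OC1=CC(C)=CC[C@@]2(C)CC[C@@](O)(C(C)C)[C@H]12)C(F)(F)F | intermediate
16 | (3R,3aR,8aR)-6,8a-dimethyl-3-(propan-2-yl)-1,2,3,3a,8,8a-hexahydroazulen-3-ol | C1=CC(C)=CC[C@@]2(C)CC[C@@](O)(C(C)C)[C@H]12 | intermediate
17 | benzene-1,2-diol (catechol) | Oc1ccccc1O | starting material
18 | 2-methoxyphenol | COc1ccccc1O | intermediate
19 | 4-bromo-2-methoxyphenol | COc1cc(Br)ccc1O | intermediate
20 | 4-hydroxy-3-methoxybenzoic acid (vanillic acid) | COc1cc(C(=O)O)ccc1O | intermediate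
21 | 6,7-epoxide of 16 (azulene locants; core C8–C9), epoxide oxygen on the face opposite the angular methyl | C1=C[C@@]2(C)O[C@H]2C[C@@]3(C)CC[C@@](O)(C(C)C)[C@H]13 | intermediate
22 | (3R,3aS,4S,7S,8aR)-3,7-dihydroxy-6,8a-dimethyl-3-(propan-2-yl)-1,2,3,3a,4,7,8,8a-octahydroazulen-4-yl 4-hydroxy-3-methoxybenzoate | COc1cc(C(=O)O[C@H]2C=C(C)[C@@H](O)C[C@@]3(C)CC[C@@](O)(C(C)C)[C@H]23)ccc1O | target

**Count and risks**
Total steps: 13 (steps 10–12 make acid 20 for the convergent last step). Longest linear sequence: 10 (steps 1–9 and 13).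

Steps most likely to fail:

Step 7. A second alkene is present, and the directed face is the one that carries the angular methyl, so chemoselectivity and face selectivity are both at stake. The fallback sets out from octalone 8 and comes back at 14; it postpones the dehydrogenation so that the dihydroxylation meets only one alkene. Reagent 10 with CeCl3 adds to 8 to give the ring-B-saturated allylic alcohol F1. OsO4·TMEDA then gives the saturated all-cis triol F2. MsCl/Et3N gives the monomesylate F3, and KOtBu rearranges it to the saturated hydroxy ketone F4. Dehydrogenation with IBX (DMSO, 70 °C), which can only go towards the methyl-bearing side, gives 14.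

Step 9. The extended enolate may form at the methyl group (exocyclic) instead of in the ring, and 14 is a base-sensitive aldol. The fallback sets out from 14 and comes back at 16; it fixes the enolate regiochemistry through an isolable silyl dienol ether. Me3SiCl/NaI/Et3N in MeCN (equilibrating conditions) gives the bis-silyl dienol ether F5. MeLi cleaves only the enol silyl ether, and PhNTf2 traps the resulting lithium dienolate as the O-silylated dienyl triflate F6. Pd(OAc)2/PPh3 with HCO2H–n-Bu3N, followed by citric acid in MeOH to remove the silyl ether, gives 16.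

Step 13 (the proposed new step). Possible failures are direct acid opening of the tertiary allylic epoxide, attack at the tertiary allyl terminus, or epoxidation on the wrong face. The fallback uses known reactions only, sets out from 16 and comes back at 22. Photo-oxygenation (O2, tetraphenylporphyrin, light, CH2Cl2, −20 °C) gives the α-face endoperoxide F7 by [4+2] addition of singlet oxygen. Thiourea in MeOH reduces it to the cis-ene-triol F8. Ac2O (1 equiv) in pyridine at −20 °C acetylates the less hindered C9 hydroxyl to give the monoacetate F9. Separately, 20 is acetylated (Ac2O, aq. NaOH) to 4-acetoxy-3-methoxybenzoic acid F10. Steglich esterification (DCC, DMAP) of F9 with F10 gives the doubly acetylated ester F11. K2CO3 in MeOH at 0 °C removes both acetates and leaves the hindered aryl ester, giving 22.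

Further compounds
F1 | step 7 | (2R,4aS)-4a,7-dimethyl-2-(propan-2-yl)-2,3,4,4a,5,6,7,8-octahydronaphthalen-2-ol (C7 epimers) | CC1CC2=C[C@](O)(C(C)C)CC[C@]2(C)CC1
F2 | step 7 | (1S,2R,4aS,8aR)-4a,7-dimethyl-2-(propan-2-yl)decahydronaphthalene-1,2,8a-triol (C7 epimers) | CC1C[C@]2(O)[C@@H](O)[C@](O)(C(C)C)CC[C@]2(C)CC1
F3 | step 7 | 1-methanesulfonate of F2 | CC1C[C@]2(O)[C@@H](OS(C)(=O)=O)[C@](O)(C(C)C)CC[C@]2(C)CC1
F4 | step 7 | (3R,3aR,8aS)-3-hydroxy-6,8a-dimethyl-3-(propan-2-yl)octahydroazulen-4(1H)-one (C6 epimers) | O=C1CC(C)CC[C@@]2(C)CC[C@@](O)(C(C)C)[C@H]12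
F5 | step 9 | bis(trimethylsilyl) dienol ether of 14 (enol O and tertiary O silylated) | C[Si](C)(C)OC1=CC(C)=CC[C@@]2(C)CC[C@@](O[Si](C)(C)C)(C(C)C)[C@H]12
F6 | step 9 | O-trimethylsilyl ether of dienyl triflate 15 | O=S(=O)(OC1=CC(C)=CC[C@@]2(C)CC[C@@](O[Si](C)(C)C)(C(C)C)[C@H]12)C(F)(F)F
F7 | step 13 | 4,7-epidioxide of 16 (azulene locants; core C6 and C9), peroxide bridge on the face opposite the angular methyl | O1[C@H]2C=C(C)[C@@H](O1)C[C@@]3(C)CC[C@@](O)(C(C)C)[C@H]23
F8 | step 13 | (3R,3aS,4S,7S,8aR)-6,8a-dimethyl-3-(propan-2-yl)-1,2,3,3a,4,7,8,8a-octahydroazulene-3,4,7-triol | O[C@H]1C=C(C)[C@@H](O)C[C@@]2(C)CC[C@@](O)(C(C)C)[C@H]12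
F9 | step 13 | 7-O-acetate of F8 | O[C@H]1C=C(C)[C@@H](OC(C)=O)C[C@@]2(C)CC[C@@](O)(C(C)C)[C@H]12
F10 | step 13 | 4-acetoxy-3-methoxybenzoic acid | CC(=O)Oc1ccc(cc1OC)C(=O)O
F11 | step 13 | 7-O-acetyl-4-O-(4-acetoxy-3-methoxybenzoyl) derivative of F8 | CC(=O)Oc1ccc(cc1OC)C(=O)O[C@H]1C=C(C)[C@@H](OC(C)=O)C[C@@]2(C)CC[C@@](O)(C(C)C)[C@H]12
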